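A smaller charge of partner, 1.80 M, goes in beside 2.0 M of substrate, and I ask which form of the substrate leads at the end of each flask.

- autumn: substrate 2.0 M; partner 1.80 M; time 10 d
- spring: substrate 2.0 M; partner 1.80 M; time 5.0 d

    substrate → intermediate (k1 = 0.037 h⁻¹)
    partner → decomposed reagent (k2 = 0.20 h⁻¹)
    substrate → target (k3 = 0.0073 h⁻¹)
    partner + intermediate → side product (k4 = 0.0030 M⁻¹ h⁻¹)

- which of these there is most of at the end, counted by the substrate in it, autumn (target / side product / substrate / intermediate)
- which of these there is most of at the end, counted by the substrate in it, spring (target / side product / substrate / intermediate)
- final amount of the leader among these, as a percentage of the substrate charged, in autumn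
- final amount of the leader among these, as a percentage of the substrate charged, in spring

Substrate leaves by two first-order steps, so I add their constants and multiply by the time. This gives 5.32 in spring and 10.6 in autumn. That pure number is the lifetimes served: how many substrate lifetimes fit into the run. The substrate left is exp(−n) of the charge, 0.489 % in spring. What has reacted divides by the selectivity of the two steps, 83.5 % to intermediate and 16.5 % to target, so I expect intermediate to lead in both flasks.

Is one number enough? Partner can take intermediate to side product, but its half-life by decomposition alone, 0.14 d, is shorter than the spring time. So I replace its falling curve by its charge held for one partner lifetime, 5.00 h. At its starting rate I reckon intermediate at 0.370 M over that span, and with partner held at its charge I reckon 2.70 % of that taken, an estimated loss of 0.499 % of the substrate charged. I commit to 83.0 % in autumn and 82.6 % in spring.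

The forecast gives intermediate at 83.1 % in autumn and intermediate at 82.7 % in spring, and says: “The partner decomposes within a few hours, well before much intermediate has built up”.

The simulation gives intermediate at 83.1 % in autumn and intermediate at 82.7 % in spring. Side product in spring stands at 0.402 %, less than my mean-curve 0.499 %. The spring flask still holds 0.49 % of its charged substrate, and exp(−n) at 5.32 lifetimes served gave 0.489 %.

The same flask as spring, read at 30 h, has served 1.33 lifetimes, which gives 26.4 % substrate and 60.9 % intermediate. Computed, that flask holds 26 % and 61.0 %.

Its constants come from no measurement; no experiment stands behind them.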